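## Retrosynthetic overview

1. Numbering: ring A is the benzene ring (C4a, C5–C8, C8a), ring B the dihydropyran (O1, C2, C3, C4), ring C the pyrone. The last disconnection is the C6–CH2–pyrone bridge, formed from an ortho-quinone methide of ring A and C3 of the 4-hydroxy-2-pyrone. The pyrone is made from 3-pentanone and malonyl dichloride.
2. Ring B is opened at O1–C2. C2 with its two methyl groups is a masked isopropenyl carbon that the C8a phenol captures in a 6-exo closure.
3. Key disconnection: C4–C4a and C3–C2 together, by an enantioselective palladium-catalysed conjunctive cross-coupling. The three partners are an aryl bromide (ring A), a vinylboronate (C3 and C4) and an isopropenyl group (C2 and both methyls). C3–B then becomes C3–OH with retention.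
4. Enabling feature: in ring B the two-carbon bridge C4H2–C3H(OH) lies between aromatic C4a and the fully substituted C2. This is a secondary carbinol (a masked C–B centre) flanked by an aryl-bearing CH2 and by a carbon that can migrate from boron as an sp2 carbon. The phenol oxygen on C8a is in place to finish the ring.
5. Order of rings: A is bought (phloroglucinol, acylated with (S)-2-methylbutanoic acid), B closes in step 7, and C is built separately (step 10) and joined last.

Key step: step 5

Assumption: the sense of induction of the ferrocenyl diphosphine in step 5 is taken by analogy with aryl- and alkenyl-migrating borates of this ligand family; should a model coupling show the opposite sense, the mirror-image ligand (also commercial) is used and nothing else changes.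

## Route

Step 1
Reactants: 1 (S)-2-methylbutanoic acid; 2 phloroglucinol (benzene-1,3,5-triol)
Product: 4 (2S)-2-methyl-1-(2,4,6-trihydroxyphenyl)butan-1-one, via acid chloride 3 (not isolated)
Conditions: (COCl)2, DMF (cat.), CH2Cl2, 0 °C to rt; then 2, AlCl3 (3.5 equiv), CH2Cl2/PhNO2, 0 to 40 °C; aq. HCl work-up
Reagents that add atoms: none
Why: Friedel–Crafts C-acylation of the very electron-rich symmetric arene should stop after one acyl group because the aluminium-chelated aryl ketone is deactivated, and the acylium pathway does not touch the alpha C–H, so the (S) centre bought with 1 should be carried over if the temperature is kept low.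

Step 2
Reactants: 4
Product: 5 (2S)-1-[2,4-bis(benzyloxy)-6-hydroxyphenyl]-2-methylbutan-1-one
Conditions: BnBr (2.1 equiv), K2CO3 (2.2 equiv), DMF, rt
Reagents that add atoms: benzyl bromide, BrCc1ccccc1
Why: Williamson etherification takes the para hydroxyl and one of the two equivalent ortho hydroxyls, whereas the last ortho hydroxyl is held in a strong hydrogen bond to the ketone and should stay free with two equivalents of halide, which marks the oxygen that becomes O1.

Step 3
Reactants: 5
Product: 6 (2S)-1-[4,6-bis(benzyloxy)-3-bromo-2-hydroxyphenyl]-2-methylbutan-1-one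
Conditions: NBS (1.0 equiv), CH2Cl2, −20 to 0 °C, dark
Reagents that add atoms: N-bromosuccinimide, O=C1CCC(=O)N1Br
Why: Electrophilic aromatic bromination is directed by the free chelated phenol to its open ortho position, which is also less crowded than the CH between the two benzyloxy groups, the usual pattern for 2-hydroxy-4,6-dialkoxyaryl ketones.

Step 4
Reactants: 6
Product: 7 (2S)-1-[4,6-bis(benzyloxy)-3-bromo-2-(methoxymethoxy)phenyl]-2-methylbutan-1-one
Conditions: MOMCl (3 equiv), i-Pr2NEt (4 equiv), Bu4NI (cat.), CH2Cl2, reflux
Reagents that add atoms: chloromethyl methyl ether, COCCl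
Why: O-alkylation to the MOM acetal removes the only acidic proton, which would otherwise protonate the borate of step 5, and the amine base is too weak to enolise the hindered ketone.

Step 5
Reactants: 7; 8 vinylboronic acid pinacol ester; 9 isopropenylmagnesium bromide
Product: 12 (2S)-1-{4,6-bis(benzyloxy)-3-[(2S)-2-hydroxy-3-methylbut-3-en-1-yl]-2-(methoxymethoxy)phenyl}-2-methylbutan-1-one, via sodium borate 10 (not isolated), via allylboronate 11 (not isolated)
Conditions: 8 (1.3 equiv), 9 (0.5 M in THF, 1.25 equiv), NaOTf (3 equiv), THF/DMSO, 0 °C to rt; then 7 (1.0 equiv), Pd(OAc)2 (5 mol %), (Rp,Rp)-1,1'-bis[bis(4-methoxy-3,5-dimethylphenyl)phosphino]-2,2'-bis[(S)-alpha-(dimethylamino)benzyl]ferrocene (MandyPhos type, 6 mol %), 60 °C; then NaBO3·4H2O, THF/H2O, rt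
Reagents that add atoms: sodium perborate tetrahydrate (source of the C3 oxygen), [Na+].[Na+].O[B-]1(O)OO[B-](O)(O)OO1
Why: Zerovalent palladium inserts into the C–Br bond of 7, NaOTf takes up the bromide, and the cationic divalent arylpalladium binds the unsubstituted vinyl group of borate 10, which triggers a 1,2-metalate shift in which the isopropenyl group moves from boron to the boron-bearing vinyl carbon (C2–C3 bond) anti to palladium, after which reductive elimination joins the former vinyl CH2 to the ring (C4–C4a bond). The closest known reaction type is the enantioselective conjunctive cross-coupling of bis(alkenyl)borates with aryl electrophiles, which gives alpha-chiral allylboronates, together with its Grignard/NaOTf variant that admits aryl bromides. No ring is closed in this step; ring B is closed in step 7. The new centre C3 is controlled by the chiral ferrocenyl diphosphine, which selects the face of the vinyl group that palladium binds, and the stereospecific perborate oxidation (retention) hands this on as the (S)-carbinol, while the (S) centre of the side chain is remote and should not be enolised. The step needs vinyl as acceptor and isopropenyl as migrating group, which the better binding of the less substituted alkene secures, and it needs the metalate shift to outrun direct alkenyl transfer and beta-hydride elimination, which the wide-bite-angle ligand and the two ortho alkoxy groups (fast reductive elimination) favour. The ketone is spared because all Grignard reagent is bound as borate (8 in slight excess) and the carbonyl group is flanked by two ortho substituents.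

Step 6
Reactants: 12
Product: 13 (2S)-1-{4,6-bis(benzyloxy)-2-hydroxy-3-[(2S)-2-hydroxy-3-methylbut-3-en-1-yl]phenyl}-2-methylbutan-1-one
Conditions: conc. HCl (cat.), MeOH, rt
Reagents that add atoms: none
Why: Acid-catalysed acetal exchange removes the aryl MOM ether ortho to the carbonyl group, the most acid-labile group present, while the benzyl ethers, the allylic alcohol and the 1,1-disubstituted alkene should survive dilute acid at room temperature.

Step 7
Reactants: 13
Product: 15 (2S)-1-[(3S)-5,7-bis(benzyloxy)-3-hydroxy-2,2-dimethyl-3,4-dihydro-2H-chromen-8-yl]-2-methylbutan-1-one, via organomercurial 14 (not isolated)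
Conditions: Hg(OCOCF3)2 (1.1 equiv), THF, 0 °C; then NaBH4 (1 equiv), 3 M aq. NaOH, 0 °C, short contact
Reagents that add atoms: none
Why: In this intramolecular oxymercuration–demercuration the only free phenol attacks the more substituted carbon of the mercurinium ion in a Markovnikov 6-exo-trig closure of ring B (O1–C2), no free beta-hydroxy cation arises that could suffer a hydride shift, the borohydride turns CH2–Hg into the second methyl group so that the transient C2 centre vanishes, and C3 is not touched.

Step 8
Reactants: 15
Product: 16 (2S)-2-methyl-1-[(3S)-3,5,7-trihydroxy-2,2-dimethyl-3,4-dihydro-2H-chromen-8-yl]butan-1-one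
Conditions: H2 (1 atm), 10% Pd/C, EtOAc/EtOH, rt
Reagents that add atoms: none
Why: Catalytic hydrogenolysis cleaves both aryl benzyl ethers under neutral conditions that should leave the chelated aryl ketone, the secondary alcohol and both stereocentres unchanged.

Step 9
Reactants: 17 3-pentanone
Product: 18 3-(trimethylsilyloxy)pent-2-ene (E/Z mixture)
Conditions: TMSOTf (1.1 equiv), Et3N (1.3 equiv), CH2Cl2, 0 °C
Reagents that add atoms: trimethylsilyl triflate, C[Si](C)(C)OS(=O)(=O)C(F)(F)F
Why: Soft enolisation and O-silylation of a symmetric ketone can give only one regioisomer, and the alkene geometry is lost in the next step.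

Step 10
Reactants: 18; 19 malonyl dichloride
Product: 20 6-ethyl-4-hydroxy-5-methyl-2H-pyran-2-one
Conditions: Et2O, −78 °C to rt
Reagents that add atoms: none
Why: C-acylation of the silyl enol ether by one acyl chloride group, then O-acylation of the enolised ketone by the other (lactonisation) and tautomerisation, is the known one-step 4-hydroxy-2-pyrone synthesis from silyl enol ethers and malonyl dichloride and builds ring C with ethyl at C6 and methyl at C5.

Step 11
Reactants: 16; 20
Product: 23 6-ethyl-4-hydroxy-5-methyl-3-({(3S)-3,5,7-trihydroxy-2,2-dimethyl-8-[(2S)-2-methylbutanoyl]-3,4-dihydro-2H-chromen-6-yl}methyl)-2H-pyran-2-one (target), via Mannich base 21 (not isolated), via quinone methide 22 (not isolated)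
Conditions: N,N-dimethylmethyleneiminium chloride (1.05 equiv), CH2Cl2/MeCN, rt; then 20 (1.5 equiv), 1,4-dioxane, 90 °C
Reagents that add atoms: N,N-dimethylmethyleneiminium chloride, C=[N+](C)C.[Cl-]
Why: Mannich aminomethylation can occur only at C6, the single free nucleophilic ring carbon, and thermal loss of dimethylamine gives an ortho-quinone methide that the acidic pyrone captures at its C3 by Michael addition, so that no free arene is left to form a symmetric dimer.

## Compound list

1 | (S)-2-methylbutanoic acid | CC[C@H](C)C(=O)O | starting material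
2 | phloroglucinol | Oc1cc(O)cc(O)c1 | starting material
3 | (S)-2-methylbutanoyl chloride | CC[C@H](C)C(=O)Cl | intermediate
4 | (2S)-2-methyl-1-(2,4,6-trihydroxyphenyl)butan-1-one | CC[C@H](C)C(=O)c1c(O)cc(O)cc1O | intermediate
5 | (2S)-1-[2,4-bis(benzyloxy)-6-hydroxyphenyl]-2-methylbutan-1-one | CC[C@H](C)C(=O)c1c(O)cc(OCc2ccccc2)cc1OCc1ccccc1 | intermediate
6 | (2S)-1-[4,6-bis(benzyloxy)-3-bromo-2-hydroxyphenyl]-2-methylbutan-1-one | CC[C@H](C)C(=O)c1c(O)c(Br)c(OCc2ccccc2)cc1OCc1ccccc1 | intermediate
7 | (2S)-1-[4,6-bis(benzyloxy)-3-bromo-2-(methoxymethoxy)phenyl]-2-methylbutan-1-one | CC[C@H](C)C(=O)c1c(OCOC)c(Br)c(OCc2ccccc2)cc1OCc1ccccc1 | intermediate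
8 | vinylboronic acid pinacol ester | C=CB1OC(C)(C)C(C)(C)O1 | starting material
9 | isopropenylmagnesium bromide | CC(=C)[Mg]Br | starting material
10 | sodium isopropenyl(vinyl)(pinacolato)borate | [Na+].C=C[B-]1(C(C)=C)OC(C)(C)C(C)(C)O1 | intermediate
11 | (2S)-1-{4,6-bis(benzyloxy)-2-(methoxymethoxy)-3-[(2S)-3-methyl-2-(4,4,5,5-tetramethyl-1,3,2-dioxaborolan-2-yl)but-3-en-1-yl]phenyl}-2-methylbutan-1-one | CC[C@H](C)C(=O)c1c(OCOC)c(C[C@H](B2OC(C)(C)C(C)(C)O2)C(C)=C)c(OCc2ccccc2)cc1OCc1ccccc1 | intermediate
12 | (2S)-1-{4,6-bis(benzyloxy)-3-[(2S)-2-hydroxy-3-methylbut-3-en-1-yl]-2-(methoxymethoxy)phenyl}-2-methylbutan-1-one | CC[C@H](C)C(=O)c1c(OCOC)c(C[C@H](O)C(C)=C)c(OCc2ccccc2)cc1OCc1ccccc1 | intermediate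
13 | (2S)-1-{4,6-bis(benzyloxy)-2-hydroxy-3-[(2S)-2-hydroxy-3-methylbut-3-en-1-yl]phenyl}-2-methylbutan-1-one | CC[C@H](C)C(=O)c1c(O)c(C[C@H](O)C(C)=C)c(OCc2ccccc2)cc1OCc1ccccc1 | intermediate
14 | {(3S)-5,7-bis(benzyloxy)-3-hydroxy-2-methyl-8-[(2S)-2-methylbutanoyl]chroman-2-yl}methylmercury trifluoroacetate (both C2 epimers) | CC[C@H](C)C(=O)c1c(OCc2ccccc2)cc(OCc2ccccc2)c2c1OC(C)(C[Hg]OC(=O)C(F)(F)F)[C@@H](O)C2 | intermediate
15 | (2S)-1-[(3S)-5,7-bis(benzyloxy)-3-hydroxy-2,2-dimethyl-3,4-dihydro-2H-chromen-8-yl]-2-methylbutan-1-one | CC[C@H](C)C(=O)c1c(OCc2ccccc2)cc(OCc2ccccc2)c2c1OC(C)(C)[C@@H](O)C2 | intermediate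
16 | (2S)-2-methyl-1-[(3S)-3,5,7-trihydroxy-2,2-dimethyl-3,4-dihydro-2H-chromen-8-yl]butan-1-one | CC[C@H](C)C(=O)c1c(O)cc(O)c2c1OC(C)(C)[C@@H](O)C2 | intermediate
17 | 3-pentanone | CCC(=O)CC | starting material
18 | 3-(trimethylsilyloxy)pent-2-ene (E/Z mixture) | CC=C(CC)O[Si](C)(C)C | intermediate
19 | malonyl dichloride | O=C(Cl)CC(=O)Cl | starting material
20 | 6-ethyl-4-hydroxy-5-methyl-2H-pyran-2-one | CCc1oc(=O)cc(O)c1C | intermediate
21 | 6-(dimethylaminomethyl) derivative of 16, as its hydrochloride | CC[C@H](C)C(=O)c1c(O)c(CN(C)C)c(O)c2c1OC(C)(C)[C@@H](O)C2.Cl | intermediate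
22 | 6-methylidene ortho-quinone methide derived from 21 | C=C1C(=O)C(C(=O)[C@@H](C)CC)=C2OC(C)(C)[C@@H](O)CC2=C1O | intermediate
23 | 6-ethyl-4-hydroxy-5-methyl-3-({(3S)-3,5,7-trihydroxy-2,2-dimethyl-8-[(2S)-2-methylbutanoyl]-3,4-dihydro-2H-chromen-6-yl}methyl)-2H-pyran-2-one | CCc1oc(=O)c(Cc2c(O)c3c(c(C(=O)[C@@H](C)CC)c2O)OC(C)(C)[C@@H](O)C3)c(O)c1C | target

## Step count

Total step count: 11. Longest linear sequence: 9 (steps 1–8 and 11). Steps 9 and 10 form the short pyrone branch.

## Steps most likely to fail

**Step 5.**
- Risk: oxidative addition into the electron-rich, doubly ortho-substituted bromide may be slow. Plain transfer of an alkenyl group from boron to palladium, or decay of the borate, could then overtake the metalate shift. The bulky aryl group may also erode the facial selectivity.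
- Fallback: it sets out from 5 and comes back at 16, using known chromene chemistry.
- The chelated phenol of 5 is alkylated with 3-chloro-3-methylbut-1-yne (CuCl2 cat., DBU, MeCN, 0 °C) to the aryl 1,1-dimethylpropargyl ether F1.
- Heating in N,N-diethylaniline brings about the aromatic propargyl Claisen rearrangement, hydrogen shift and oxa-electrocyclisation at the only free ortho carbon. This gives the 8-acyl-2,2-dimethyl-2H-chromene F2.
- Jacobsen–Katsuki epoxidation follows, with (S,S)-N,N'-bis(3,5-di-tert-butylsalicylidene)-1,2-cyclohexanediaminomanganese chloride (trivalent manganese), NaOCl and 4-phenylpyridine N-oxide. It should give the (3S,4S)-epoxide F3.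
- H2 over Pd/C cleaves the benzylic C4–O bond and both benzyl ethers to give 16.

**Step 7.**
- Risk: mercuration of the free ring position, sluggish capture of the mercurinium ion by the hydrogen-bonded phenol, or attack of borohydride on the ketone during demercuration.
- Fallback: it sets out from 13 and comes back at 16.
- Iodoetherification (N-iodosuccinimide, NaHCO3, CH2Cl2, 0 °C) closes ring B in the same 6-exo sense to the 2-(iodomethyl)chromanol F4, as a mixture of C2 epimers that converge.
- A single hydrogenolysis (H2, Pd/C, NaOAc, MeOH/EtOAc) removes the C–I bond, any ring iodine and both benzyl groups. Neither mercury nor a hydride reagent is needed.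

**Step 11.**
- Risk: the CH2 unit may be exchanged between the partners by a retro-Mannich process, which would lead to symmetric methylene dimers. Loss of the amine may also be slow.
- Fallback: it sets out from 16 and comes back at 23, with the bridging carbon at the aldehyde level.
- Vilsmeier–Haack formylation (POCl3, DMF, EtOAc; the aqueous hydrolysis also cleaves any transient formate at O3) gives the 6-carbaldehyde F5.
- Organocatalytic reductive alkylation of 20 follows (L-proline cat., Hantzsch ester, CH2Cl2/EtOH, rt). It proceeds through the Knoevenagel adduct F6, which is reduced in the flask by conjugate hydride transfer to 23. Cross-selectivity is built in, because only one partner carries the aldehyde.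

## Further compounds

F1 | step 5 | (2S)-1-{2,4-bis(benzyloxy)-6-[(2-methylbut-3-yn-2-yl)oxy]phenyl}-2-methylbutan-1-one | CC[C@H](C)C(=O)c1c(OC(C)(C)C#C)cc(OCc2ccccc2)cc1OCc1ccccc1
F2 | step 5 | (2S)-1-[5,7-bis(benzyloxy)-2,2-dimethyl-2H-chromen-8-yl]-2-methylbutan-1-one | CC[C@H](C)C(=O)c1c(OCc2ccccc2)cc(OCc2ccccc2)c2c1OC(C)(C)C=C2
F3 | step 5 | (3S,4S)-3,4-epoxide of F2 | CC[C@H](C)C(=O)c1c(OCc2ccccc2)cc(OCc2ccccc2)c2c1OC(C)(C)[C@H]1O[C@H]12
F4 | step 7 | (2S)-1-[(3S)-5,7-bis(benzyloxy)-3-hydroxy-2-(iodomethyl)-2-methyl-3,4-dihydro-2H-chromen-8-yl]-2-methylbutan-1-one (both C2 epimers) | CC[C@H](C)C(=O)c1c(OCc2ccccc2)cc(OCc2ccccc2)c2c1OC(C)(CI)[C@@H](O)C2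
F5 | step 11 | (3S)-3,5,7-trihydroxy-2,2-dimethyl-8-[(2S)-2-methylbutanoyl]-3,4-dihydro-2H-chromene-6-carbaldehyde | CC[C@H](C)C(=O)c1c(O)c(C=O)c(O)c2c1OC(C)(C)[C@@H](O)C2
F6 | step 11 | 3-arylmethylidene-6-ethyl-5-methylpyran-2,4-dione (Knoevenagel adduct of F5 and 20) | CCC1=C(C)C(=O)C(=Cc2c(O)c3c(c(C(=O)[C@@H](C)CC)c2O)OC(C)(C)[C@@H](O)C3)C(=O)O1
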